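## The problem

The target is a labd-7-ene (labdane numbering throughout; the C15 bicycles are named as drimanes, which share the ring and C11 locants). It is a trans-fused decalin with an equatorial 2α-hydroxyl, gem-dimethyl C4, the angular C20 methyl on quaternary C10 and a trisubstituted C7=C8 olefin; C9 carries a C11–C15 chain with a methyl-bearing stereocentre at C13 and a (Z)-p-coumarate on O15. Five stereocentres (2S,5S,9S,10S,13S) have to be set. The four ring centres can be relayed: C2 can dictate C10 if the two are tied together, and the β-axial C20 methyl then screens the β face of ring B, so that reagents reach C5, C7 and C9 from the α side. C13 lies five bonds from C9, receives no such help and must be bought in. The C7=C8 olefin is less stable than its tetrasubstituted C8=C9 isomer and C9 is allylic, so the olefin position must be fixed by a regiospecific step, and strong acid or isomerising hydrogenation catalysts must be avoided afterwards. The (Z)-cinnamate with its free phenol isomerises to E under light, acid or nucleophilic base and would not survive hydride, diimide or ylide chemistry; it must be built last, on the primary O15 in the presence of the secondary 2-hydroxyl. The feature that opens the plan is twofold: ring A with its oxygen (C1–C5, C10, C18–C20) is the skeleton of (4R,6R)-actinol, and the 2α oxygen is 1,3-cis to the C10–C9 bond, so an acyl group hung on that oxygen can become C11 while C17–C8–C9–C11 is a but-2-ynoate unit facing a C10=C5–C6=C7 diene.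

## Retrosynthesis

**Coumarate.** The acyl–O15 bond and the Cα=Cβ bond of the cinnamate are cut: 34 comes from its bis-silyl ether 33, 33 from phosphonoacetate 30 and aldehyde 31, and 30 from alcohol 28 and acid 29. Esterifying 28 with a preformed (Z)-acid would need a separate synthesis of that acid and risks Z/E leakage on activation. A Z-selective olefination on the substrate uses two purchasable pieces and creates the labile olefin one step before the end. The precursor 28 has no chromophore and no Michael acceptor. The forward steps must be Z-selective and must address O15 only, which is ensured by keeping O2 silylated until the last step.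

**C11–C12.** This bond is cut as the C11=C12 olefin of 26 (reduced to 27, then unmasked at O15 to 28), giving aldehyde 19 and phosphonium salt 24. C11 is already present as a carboxyl carbon after the key step, so only C12–C15 has to be added. The alternatives are worse: a cut at C9–C11 would require a stereoselective alkylation at C9, and a cut at C12–C13 puts the stereocentre at the junction. Salt 24 carries C13 from the chiral pool (20 → 21 → 22 → 23 → 24). The Wittig reaction must outrun enolisation of the β,γ-unsaturated aldehyde, and the reduction of C11=C12 must leave C7=C8 in place.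

**C7=C8 and the C9 hydrogen.** Aldehyde 19 comes from alcohol 18 and ester 17. In 17 the olefin is moved back to C8=C9 and an oxygen is placed on C7, which leads to allylic alcohol 14 and enone 13. The shorter-looking route, deconjugative protonation of the C8=C9 enoate, is rejected: kinetic γ-deprotonation of such esters takes the hydrogen on the substituent cis to the ester, here the C17 methyl, and would give the exocyclic 8(17)-olefin. A reductive allylic transposition (through 15 and 16) is regiospecific, because the hydrogen can only arrive at C9, and stereospecific, because it arrives on the face that holds the diazene. The forward sequence needs a 7β-alcohol and a displacement with inversion.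

**C5 hydrogen, C7 oxygen, lactone.** Enone 13 is traced through 12 (silyl ether removed), 11 (C5=C6 restored), 10 (lactone reclosed) to 9 (C7 deoxygenated). C7 is oxidised while it is doubly allylic and while the lactone masks both O2 and C11, so no protecting group is needed. The oxidation also removes the acidic doubly allylic hydrogens before base is used to open the lactone. Opening before hydrogenation lets ring A return to the chair with C20 axial, so hydrogen adds to C5 from the α face. The precursor 9 is a tricycle with only two stereocentres.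

**Key disconnection.** C9–C10 and C7–C8 of 9 are cut by a retro-Diels–Alder reaction to ester 8. The intermolecular version has no control over which face of C10 reacts and only electronic control of regiochemistry. The tether through O2 makes the facial outcome a geometric necessity and fixes the regiochemistry by its length, and both tether atoms (O2, C11) stay in the target. Ester 8 is monocyclic with one stereocentre. The forward reaction must tolerate a fully substituted diene terminus and close a bridged lactone.

**Diene and ester.** The ester C–O bond of 8 is cut to dienol 6 and but-2-ynoic acid 7. The vinyl–ring bond is cut to enol triflate 4, which comes from silyl ether 2 (through enolate 3) and actinol 1. A cross-coupling is preferred to vinyl-metal addition and dehydration, which passes through a tertiary allylic carbinol prone to allylic rearrangement. Ketone 2 has a single enolisable position, so the triflate regiochemistry is unambiguous. The methyl-bearing stereocentre of actinol is erased on purpose; only the carbinol centre (C2 of the target) is kept.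

## Roads not taken

**Alternative 1:** Ring A is cut at C1–C10 and C4–C5. A chiral oxazaborolidinium Lewis acid would catalyse the Diels–Alder reaction of 2,6-dimethyl-1,4-benzoquinone A1 with 4-methyl-2-(triisopropylsilyloxy)penta-1,3-diene A2 to the cis-fused enedione A3.
- Merits: both ring-A bonds, quaternary C10 and C5 arise in one catalytic asymmetric step from achiral pieces, with no chiral pool. The C9 carbonyl sits where the chain must be attached, which is a more direct handle than the C11 acid level of the chosen plan.
- Weak points: the diene terminus that forms C4–C5 is fully substituted and carries a cis methyl, the least reactive kind of terminus. A3 is cis-fused and must be epimerised at C5. The C6 carbonyl must be deleted, and the C9 carbonyl must be turned into a CH bearing the chain with 9α-H without moving C7=C8. The C2 ketone must be reduced to the equatorial 2α-alcohol against the kinetic preference, because axial hydride delivery from the β face is blocked by the 4β and 10β methyls.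
- Comparison: this road is better in catalytic enantiocontrol and in the C9 handle. The chosen plan sets against it C2 bought in the right configuration and oxidation state, and a ring B that needs one temporary oxygen (C7) where A3 needs three carbonyl groups reworked.

**Alternative 2:** C4–C5 and C9–C10 are cut in one radical cascade. Hydrogen-atom transfer from a metal hydride to a terminal 1,1-disubstituted olefin gives the C4 radical, two 6-endo closures follow, and loss of a hydrogen from C7 would give ester A4.
- Merits: both rings, C5, C9, C10 and the C7=C8 olefin in a single step, with C11 and C12 already in place. In step count this road is clearly superior to the chosen plan.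
- Weak points: all relative configuration is relayed from the single C2 carbinol through a chair–chair folding in which the silyloxy group has only a small equatorial preference. Termination can give the 7-ene, the 8(17)-ene or the 8-ene, and the intermediate radicals can be reduced early. The acyclic precursor, with two defined trisubstituted olefins and an enantiopure carbinol, needs its own asymmetric synthesis, and C13 is still open.
- Comparison: the chosen plan is longer. It sets against this a C10 configuration that cannot come out otherwise, strongly biased substrate control at C5 and C9, and an olefin position fixed by a regiospecific transposition.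

**Alternative 3:** Only C1–C10 is cut. A phenoxide, formed with a strong alkoxide base, alkylates its methyl-bearing ortho carbon with a tethered primary iodide, closing ring A and dearomatising ring B to dienone A5.
- Merits: a simple aromatic precursor. C-alkylation is geometrically favoured, since O-alkylation would need an eight-membered ring. Quaternary C10, the C7=C8 olefin and a C9 carbonyl handle are obtained in fewer steps than lactone 9.
- Weak points: the C10 configuration rests on 1,3-induction from C2 in the alkylation transition state. The 6,6-disubstituted cyclohexa-2,4-dienone is prone to [4+2] dimerisation. C5=C6 must be saturated selectively within a dienone, and the C9 ketone must become a CH carrying the chain with 9α-H, where addition followed by deoxygenation of a doubly allylic tertiary alcohol is not regiocontrolled.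
- Comparison: A5 is reached faster than 9. The chosen plan sets against this that 9 already carries C11 and has C10 fixed by geometry, and that C9 is later set by a stereospecific hydrogen transfer.

Key step: step 6

Assumption: (4R,6R)-actinol 1 and [bis(2,2,2-trifluoroethoxy)phosphoryl]acetic acid 29 are taken as purchasable; the acid is otherwise one hydrolysis step from its commercial methyl ester.

## Steps

Step 1
Reactants: 1 (4R,6R)-4-hydroxy-2,2,6-trimethylcyclohexan-1-one
Product: 2 (4R,6R)-4-[(tert-butyldimethylsilyl)oxy]-2,2,6-trimethylcyclohexan-1-one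
Conditions: TBSCl, imidazole, DMF, rt
Reagents that add atoms: tert-butyldimethylsilyl chloride, CC(C)(C)[Si](C)(C)Cl
Why: Silyl ether formation on the secondary alcohol; ketone and stereocentres are untouched.

Step 2
Reactants: 2 (4R,6R)-4-[(tert-butyldimethylsilyl)oxy]-2,2,6-trimethylcyclohexan-1-one
Product: 4 (4R)-4-[(tert-butyldimethylsilyl)oxy]-2,6,6-trimethylcyclohex-1-en-1-yl trifluoromethanesulfonate, via lithium enolate 3 (not isolated)
Conditions: LiN(i-Pr)2, THF, −78 to 0 °C; then PhNTf2, 0 °C to rt
Reagents that add atoms: N-phenylbis(trifluoromethanesulfonimide), O=S(=O)(N(c1ccccc1)S(=O)(=O)C(F)(F)F)C(F)(F)F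
Why: Enolate formation and O-triflation; the ketone has one enolisable position, so a single tetrasubstituted enol triflate should form. The methyl-bearing stereocentre is erased deliberately and the carbinol centre is not affected.

Step 3
Reactants: 4 (4R)-4-[(tert-butyldimethylsilyl)oxy]-2,6,6-trimethylcyclohex-1-en-1-yl trifluoromethanesulfonate
Product: 5 tert-butyldimethyl{[(1R)-3,5,5-trimethyl-4-vinylcyclohex-3-en-1-yl]oxy}silane
Conditions: CH2=CHSnBu3, Pd(PPh3)4 (5 mol %), LiCl, THF, reflux
Reagents that add atoms: tributyl(vinyl)stannane, C=C[Sn](CCCC)(CCCC)CCCC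
Why: Stille cross-coupling of a hindered cyclohexenyl triflate, with LiCl assisting transmetalation; it gives the 2,6,6-trimethyl-1-vinylcyclohexene diene without a dehydration step.

Step 4
Reactants: 5 tert-butyldimethyl{[(1R)-3,5,5-trimethyl-4-vinylcyclohex-3-en-1-yl]oxy}silane
Product: 6 (1R)-3,5,5-trimethyl-4-vinylcyclohex-3-en-1-ol
Conditions: Bu4NF, THF, rt
Reagents that add atoms: none
Why: Fluoride desilylation under non-acidic conditions, which the diene tolerates.

Step 5
Reactants: 6 (1R)-3,5,5-trimethyl-4-vinylcyclohex-3-en-1-ol; 7 but-2-ynoic acid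
Product: 8 (1R)-3,5,5-trimethyl-4-vinylcyclohex-3-en-1-yl but-2-ynoate
Conditions: DCC, DMAP (cat.), CH2Cl2, 0 °C to rt
Reagents that add atoms: none
Why: Steglich esterification; low temperature and only catalytic DMAP limit ynoate-to-allenoate isomerisation.

Step 6
Reactants: 8 (1R)-3,5,5-trimethyl-4-vinylcyclohex-3-en-1-yl but-2-ynoate
Product: 9 2α-hydroxydrima-5,8-dien-11-oic acid 2,11-lactone (10β-methyl; lactone bridge on the α face of ring A)
Conditions: o-dichlorobenzene (0.005 M), BHT (cat.), degassed, 170–180 °C, sealed tube
Reagents that add atoms: none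
Why: Proposed new method: a concerted thermal [4+2] cycloaddition between the s-cis C10=C5–C6=C7 diene and the tethered ynoate forms C9–C10 and C7–C8 in one event; the closest known reaction type is the ester-tethered intramolecular Diels–Alder reaction of alkynoates of 2,6,6-trimethyl-1-vinylcyclohexenols that closes a fused butenolide from the allylic position, whereas here the tether starts one carbon further away and must close a bridge. Ring B closes as a cyclohexa-1,4-diene by the cycloaddition itself, and the six-membered lactone (C10–C1–C2–O–C11–C9) closes through the C9–C10 bond in a bridged mode, giving with ring A a 2-oxabicyclo[3.3.1]nonane comparable to the easily formed lactone of cis-3-hydroxycyclohexaneacetic acid. The one new stereocentre, quaternary C10, is controlled by C2 through the tether: only addition to the α face of C10 lets the chain span O2 and C9, so C9 must arrive cis to the C2 oxygen and C20 is pushed to the β face. The step needs facial selectivity (secured geometrically), regioselectivity (the tether length allows only the carbonyl-bearing alkyne carbon to reach C10, which puts C11 on C9 and the methyl on C8) and preference for the intramolecular path over oligomerisation (high dilution). The cost is an s-cis ester and an axial C2–O bond syn to the 4α-methyl in the transition state, hence the high temperature; intramolecularity compensates for the fully substituted terminus C10. Oxygen is excluded because C7 of 9 is doubly allylic.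

Step 7
Reactants: 9 2α-hydroxydrima-5,8-dien-11-oic acid 2,11-lactone
Product: 10 2α-hydroxy-7-oxodrima-5,8-dien-11-oic acid 2,11-lactone
Conditions: Mn(OAc)3·2H2O (10 mol %), t-BuOOH (5 equiv), 3 Å MS, EtOAc, rt
Reagents that add atoms: tert-butyl hydroperoxide, CC(C)(C)OO
Why: Radical allylic oxidation by tert-butylperoxyl chemistry; C7 is the only doubly allylic methylene and should give the cross-conjugated dienone. On the lactone no protecting group is needed, and the acidic doubly allylic hydrogens are gone before base is used.

Step 8
Reactants: 10 2α-hydroxy-7-oxodrima-5,8-dien-11-oic acid 2,11-lactone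
Product: 11 methyl 2α-hydroxy-7-oxodrima-5,8-dien-11-oate
Conditions: K2CO3 (0.2 equiv), MeOH, 0 °C; AcOH quench
Reagents that add atoms: methanol, CO
Why: Transesterification of the bridged lactone by methoxide at the acyl carbon; release of the bridge, with ring A returning to its chair, should drive the opening. The C2–O bond is not broken, so C2 keeps its configuration.

Step 9
Reactants: 11 methyl 2α-hydroxy-7-oxodrima-5,8-dien-11-oate
Product: 12 methyl 2α-hydroxy-7-oxodrim-8-en-11-oate (5α-H)
Conditions: H2 (1 atm), 10% Pd/C, EtOAc, rt; stopped after one equivalent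
Reagents that add atoms: none
Why: Heterogeneous catalytic hydrogenation of the less substituted enone double bond; hydrogen should add to C5 from the α face, opposite the axial C20 and 4β methyls, giving the trans ring fusion (new stereocentre C5, controlled by C10). The tetrasubstituted, ester-bearing C8=C9 bond is too hindered to compete.

Step 10
Reactants: 12 methyl 2α-hydroxy-7-oxodrim-8-en-11-oate
Product: 13 methyl 2α-[(tert-butyldimethylsilyl)oxy]-7-oxodrim-8-en-11-oate
Conditions: TBSCl, imidazole, DMF, rt
Reagents that add atoms: tert-butyldimethylsilyl chloride, CC(C)(C)[Si](C)(C)Cl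
Why: Silylation of the equatorial secondary alcohol; it keeps O2 out of the Mitsunobu, oxidation and acylation steps that follow.

Step 11
Reactants: 13 methyl 2α-[(tert-butyldimethylsilyl)oxy]-7-oxodrim-8-en-11-oate
Product: 14 methyl 2α-[(tert-butyldimethylsilyl)oxy]-7β-hydroxydrim-8-en-11-oate
Conditions: NaBH4, CeCl3·7H2O, MeOH, −40 °C
Reagents that add atoms: none
Why: Luche 1,2-reduction of the enone; the small hydride should attack C7 axially from the α face and give the equatorial 7β-alcohol (temporary stereocentre C7). The ester is not reduced.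

Step 12
Reactants: 14 methyl 2α-[(tert-butyldimethylsilyl)oxy]-7β-hydroxydrim-8-en-11-oate
Product: 17 methyl 2α-[(tert-butyldimethylsilyl)oxy]drim-7-en-11-oate (5α-H/9α-H), via 7α-sulfonylhydrazine adduct 15 (not isolated), via 7α-allylic diazene 16 (not isolated)
Conditions: 2-nitrobenzenesulfonylhydrazide, PPh3, DEAD, N-methylmorpholine, −30 °C; then rt
Reagents that add atoms: none
Why: Myers reductive allylic transposition: Mitsunobu displacement with inversion places the sulfonylhydrazine on the α face of C7 (an SN2′ path is closed because C9 is fully substituted), and loss of sulfinic acid gives the allylic diazene. A suprafacial retro-ene shift then delivers hydrogen to the α face of C9 while the double bond moves to C7=C8 and N2 leaves. C9 (9α-H) is thus set by C7, which was set by C10.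

Step 13
Reactants: 17 methyl 2α-[(tert-butyldimethylsilyl)oxy]drim-7-en-11-oate
Product: 18 2α-[(tert-butyldimethylsilyl)oxy]drim-7-en-11-ol
Conditions: LiAlH4, THF, 0 °C
Reagents that add atoms: none
Why: Hydride reduction of the ester to the primary alcohol; reduction is faster than any enolisation, so C9 and the olefin position are kept.

Step 14
Reactants: 18 2α-[(tert-butyldimethylsilyl)oxy]drim-7-en-11-ol
Product: 19 2α-[(tert-butyldimethylsilyl)oxy]drim-7-en-11-al
Conditions: Dess–Martin periodinane, NaHCO3, CH2Cl2, 0 °C; used at once
Reagents that add atoms: none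
Why: Dess–Martin oxidation under buffered, non-basic conditions, chosen because the β,γ-unsaturated aldehyde can epimerise at C9 or conjugate.

Step 15
Reactants: 20 dimethyl (R)-methylsuccinate
Product: 21 (2R)-2-methylbutane-1,4-diol
Conditions: LiAlH4, THF, 0 °C to rt
Reagents that add atoms: none
Why: Hydride reduction of both esters; α-branched esters are reduced without racemisation.

Step 16
Reactants: 21 (2R)-2-methylbutane-1,4-diol
Product: 22 (2R)-4-[(tert-butyldimethylsilyl)oxy]-2-methylbutan-1-ol
Conditions: TBSCl (0.95 equiv), imidazole, CH2Cl2, −30 °C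
Reagents that add atoms: tert-butyldimethylsilyl chloride, CC(C)(C)[Si](C)(C)Cl
Why: Selective monosilylation; the unbranched CH2CH2OH terminus should react faster than the β-branched CH2OH at low temperature with a slight deficit of silyl chloride.

Step 17
Reactants: 22 (2R)-4-[(tert-butyldimethylsilyl)oxy]-2-methylbutan-1-ol
Product: 23 tert-butyl{[(3R)-4-iodo-3-methylbutyl]oxy}dimethylsilane
Conditions: I2, PPh3, imidazole, CH2Cl2, 0 °C
Reagents that add atoms: iodine, II
Why: Appel-type iodination of a primary alcohol; the stereocentre is not involved.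

Step 18
Reactants: 23 tert-butyl{[(3R)-4-iodo-3-methylbutyl]oxy}dimethylsilane
Product: 24 {(2R)-4-[(tert-butyldimethylsilyl)oxy]-2-methylbutyl}triphenylphosphonium iodide
Conditions: PPh3, i-Pr2NEt (cat.), MeCN, reflux
Reagents that add atoms: triphenylphosphine, c1ccc(cc1)P(c1ccccc1)c1ccccc1
Why: SN2 quaternisation of PPh3 by the primary iodide; the stereocentre β to phosphorus has no acidifying group and is configurationally safe.

Step 19
Reactants: 19 2α-[(tert-butyldimethylsilyl)oxy]drim-7-en-11-al; 24 {(2R)-4-[(tert-butyldimethylsilyl)oxy]-2-methylbutyl}triphenylphosphonium iodide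
Product: 26 (11Z,13R)-2α,15-bis[(tert-butyldimethylsilyl)oxy]labda-7,11-diene, via phosphorus ylide 25 (not isolated)
Conditions: NaN(SiMe3)2, THF, −78 to 0 °C; then 19, −78 to 0 °C
Reagents that add atoms: none
Why: Wittig olefination with a non-stabilised ylide; addition at −78 °C should be faster than enolisation of the aldehyde. The Z-olefin is expected, but its geometry is irrelevant, and no new stereocentre is formed (the 13R descriptor reflects only the neighbouring double bond).

Step 20
Reactants: 26 (11Z,13R)-2α,15-bis[(tert-butyldimethylsilyl)oxy]labda-7,11-diene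
Product: 27 (13S)-2α,15-bis[(tert-butyldimethylsilyl)oxy]labd-7-ene
Conditions: TsNHNH2, NaOAc, DME/H2O, reflux, portionwise
Reagents that add atoms: none
Why: Diimide reduction; concerted syn hydrogen transfer should occur at the cis-disubstituted C11=C12 bond much faster than at the trisubstituted C7=C8 bond, and without a metal hydride the ring olefin cannot migrate.

Step 21
Reactants: 27 (13S)-2α,15-bis[(tert-butyldimethylsilyl)oxy]labd-7-ene
Product: 28 (13S)-2α-[(tert-butyldimethylsilyl)oxy]labd-7-en-15-ol
Conditions: CSA (10 mol %), MeOH/CH2Cl2, 0 °C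
Reagents that add atoms: none
Why: Acid-catalysed methanolysis of the primary silyl ether, which should be cleaved well before the secondary one on C2; the acid is too weak to move C7=C8.

Step 22
Reactants: 28 (13S)-2α-[(tert-butyldimethylsilyl)oxy]labd-7-en-15-ol; 29 [bis(2,2,2-trifluoroethoxy)phosphoryl]acetic acid
Product: 30 (13S)-2α-[(tert-butyldimethylsilyl)oxy]labd-7-en-15-yl [bis(2,2,2-trifluoroethoxy)phosphoryl]acetate
Conditions: EDC·HCl, DMAP (cat.), CH2Cl2, 0 °C to rt
Reagents that add atoms: none
Why: Carbodiimide esterification of the only free (primary) hydroxyl.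

Step 23
Reactants: 30 (13S)-2α-[(tert-butyldimethylsilyl)oxy]labd-7-en-15-yl [bis(2,2,2-trifluoroethoxy)phosphoryl]acetate; 31 4-[(tert-butyldimethylsilyl)oxy]benzaldehyde
Product: 33 (13S)-2α-[(tert-butyldimethylsilyl)oxy]labd-7-en-15-yl (Z)-3-{4-[(tert-butyldimethylsilyl)oxy]phenyl}prop-2-enoate, via potassium phosphonate carbanion 32 (not isolated)
Conditions: KN(SiMe3)2, 18-crown-6, THF, −78 °C; then 31, −78 °C
Reagents that add atoms: none
Why: Still–Gennari variant of the Horner–Wadsworth–Emmons reaction; with the trifluoroethyl phosphonate and a dissociated potassium counter-ion, elimination from the kinetic adduct is fast and irreversible, which should give the Z-cinnamate. Aromatic aldehydes are good substrates.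

Step 24
Reactants: 33 (13S)-2α-[(tert-butyldimethylsilyl)oxy]labd-7-en-15-yl (Z)-3-{4-[(tert-butyldimethylsilyl)oxy]phenyl}prop-2-enoate
Product: 34 (2S,5S,9S,10S,13S)-2-hydroxylabd-7-en-15-yl (Z)-3-(4-hydroxyphenyl)prop-2-enoate (CNP0301213.1)
Conditions: HF·pyridine, pyridine, THF, 0 °C to rt, dark
Reagents that add atoms: none
Why: Fluoride cleavage of the aryl and secondary alkyl silyl ethers in a buffered, weakly acidic medium; no base that could isomerise the Z-olefin or cleave the ester is present, light is excluded, and C7=C8 should stay in place.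

## Compound list

1 | (4R,6R)-4-hydroxy-2,2,6-trimethylcyclohexan-1-one, (4R,6R)-actinol | CC1(C)C[C@H](O)C[C@@H](C)C1=O | starting material
2 | (4R,6R)-4-[(tert-butyldimethylsilyl)oxy]-2,2,6-trimethylcyclohexan-1-one | CC1(C)C[C@H](O[Si](C)(C)C(C)(C)C)C[C@@H](C)C1=O | intermediate
3 | lithium (4R)-4-[(tert-butyldimethylsilyl)oxy]-2,6,6-trimethylcyclohex-1-en-1-olate | [Li+].[O-]C1=C(C)C[C@@H](O[Si](C)(C)C(C)(C)C)CC1(C)C | intermediate
4 | (4R)-4-[(tert-butyldimethylsilyl)oxy]-2,6,6-trimethylcyclohex-1-en-1-yl trifluoromethanesulfonate | CC1=C(OS(=O)(=O)C(F)(F)F)C(C)(C)C[C@H](O[Si](C)(C)C(C)(C)C)C1 | intermediate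
5 | tert-butyldimethyl{[(1R)-3,5,5-trimethyl-4-vinylcyclohex-3-en-1-yl]oxy}silane | CC1=C(C=C)C(C)(C)C[C@H](O[Si](C)(C)C(C)(C)C)C1 | intermediate
6 | (1R)-3,5,5-trimethyl-4-vinylcyclohex-3-en-1-ol | CC1=C(C=C)C(C)(C)C[C@H](O)C1 | intermediate
7 | but-2-ynoic acid | CC#CC(=O)O | starting material
8 | (1R)-3,5,5-trimethyl-4-vinylcyclohex-3-en-1-yl but-2-ynoate | CC#CC(=O)O[C@@H]1CC(C)=C(C=C)C(C)(C)C1 | intermediate
9 | 2α-hydroxydrima-5,8-dien-11-oic acid 2,11-lactone (10β-methyl) | CC1=C2C(=O)O[C@@H]3C[C@@]2(C)C(=CC1)C(C)(C)C3 | intermediate
10 | 2α-hydroxy-7-oxodrima-5,8-dien-11-oic acid 2,11-lactone | CC1=C2C(=O)O[C@@H]3C[C@@]2(C)C(=CC1=O)C(C)(C)C3 | intermediate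
11 | methyl 2α-hydroxy-7-oxodrima-5,8-dien-11-oate | CC1=C(C(=O)OC)[C@@]2(C)C[C@@H](O)CC(C)(C)C2=CC1=O | intermediate
12 | methyl 2α-hydroxy-7-oxodrim-8-en-11-oate (5α-H) | CC1=C(C(=O)OC)[C@@]2(C)C[C@@H](O)CC(C)(C)[C@@H]2CC1=O | intermediate
13 | methyl 2α-[(tert-butyldimethylsilyl)oxy]-7-oxodrim-8-en-11-oate | CC1=C(C(=O)OC)[C@@]2(C)C[C@@H](O[Si](C)(C)C(C)(C)C)CC(C)(C)[C@@H]2CC1=O | intermediate
14 | methyl 2α-[(tert-butyldimethylsilyl)oxy]-7β-hydroxydrim-8-en-11-oate | CC1=C(C(=O)OC)[C@@]2(C)C[C@@H](O[Si](C)(C)C(C)(C)C)CC(C)(C)[C@@H]2C[C@@H]1O | intermediate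
15 | methyl 2α-[(tert-butyldimethylsilyl)oxy]-7α-[1-(2-nitrobenzenesulfonyl)hydrazin-1-yl]drim-8-en-11-oate | CC1=C(C(=O)OC)[C@@]2(C)C[C@@H](O[Si](C)(C)C(C)(C)C)CC(C)(C)[C@@H]2C[C@H]1N(N)S(=O)(=O)c1ccccc1[N+](=O)[O-] | intermediate
16 | methyl 2α-[(tert-butyldimethylsilyl)oxy]-7α-diazenyldrim-8-en-11-oate | CC1=C(C(=O)OC)[C@@]2(C)C[C@@H](O[Si](C)(C)C(C)(C)C)CC(C)(C)[C@@H]2C[C@H]1N=N | intermediate
17 | methyl 2α-[(tert-butyldimethylsilyl)oxy]drim-7-en-11-oate (5α-H, 9α-H, 10β-methyl) | CC1=CC[C@H]2C(C)(C)C[C@H](O[Si](C)(C)C(C)(C)C)C[C@]2(C)[C@H]1C(=O)OC | intermediate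
18 | 2α-[(tert-butyldimethylsilyl)oxy]drim-7-en-11-ol | CC1=CC[C@H]2C(C)(C)C[C@H](O[Si](C)(C)C(C)(C)C)C[C@]2(C)[C@H]1CO | intermediate
19 | 2α-[(tert-butyldimethylsilyl)oxy]drim-7-en-11-al | CC1=CC[C@H]2C(C)(C)C[C@H](O[Si](C)(C)C(C)(C)C)C[C@]2(C)[C@H]1C=O | intermediate
20 | dimethyl (R)-methylsuccinate | COC(=O)[C@H](C)CC(=O)OC | starting material
21 | (2R)-2-methylbutane-1,4-diol | OC[C@H](C)CCO | intermediate
22 | (2R)-4-[(tert-butyldimethylsilyl)oxy]-2-methylbutan-1-ol | OC[C@H](C)CCO[Si](C)(C)C(C)(C)C | intermediate
23 | tert-butyl{[(3R)-4-iodo-3-methylbutyl]oxy}dimethylsilane | IC[C@H](C)CCO[Si](C)(C)C(C)(C)C | intermediate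
24 | {(2R)-4-[(tert-butyldimethylsilyl)oxy]-2-methylbutyl}triphenylphosphonium iodide | c1ccccc1[P+](c1ccccc1)(c1ccccc1)C[C@H](C)CCO[Si](C)(C)C(C)(C)C.[I-] | intermediate
25 | {(2R)-4-[(tert-butyldimethylsilyl)oxy]-2-methylbutylidene}triphenylphosphorane | c1ccccc1P(c1ccccc1)(c1ccccc1)=C[C@H](C)CCO[Si](C)(C)C(C)(C)C | intermediate
26 | (11Z,13R)-2α,15-bis[(tert-butyldimethylsilyl)oxy]labda-7,11-diene | CC1=CC[C@H]2C(C)(C)C[C@H](O[Si](C)(C)C(C)(C)C)C[C@]2(C)[C@H]1/C=C\[C@H](C)CCO[Si](C)(C)C(C)(C)C | intermediate
27 | (13S)-2α,15-bis[(tert-butyldimethylsilyl)oxy]labd-7-ene | CC1=CC[C@H]2C(C)(C)C[C@H](O[Si](C)(C)C(C)(C)C)C[C@]2(C)[C@H]1CC[C@H](C)CCO[Si](C)(C)C(C)(C)C | intermediate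
28 | (13S)-2α-[(tert-butyldimethylsilyl)oxy]labd-7-en-15-ol | CC1=CC[C@H]2C(C)(C)C[C@H](O[Si](C)(C)C(C)(C)C)C[C@]2(C)[C@H]1CC[C@H](C)CCO | intermediate
29 | [bis(2,2,2-trifluoroethoxy)phosphoryl]acetic acid | OC(=O)CP(=O)(OCC(F)(F)F)OCC(F)(F)F | starting material
30 | (13S)-2α-[(tert-butyldimethylsilyl)oxy]labd-7-en-15-yl [bis(2,2,2-trifluoroethoxy)phosphoryl]acetate | CC1=CC[C@H]2C(C)(C)C[C@H](O[Si](C)(C)C(C)(C)C)C[C@]2(C)[C@H]1CC[C@H](C)CCOC(=O)CP(=O)(OCC(F)(F)F)OCC(F)(F)F | intermediate
31 | 4-[(tert-butyldimethylsilyl)oxy]benzaldehyde | O=Cc1ccc(O[Si](C)(C)C(C)(C)C)cc1 | starting material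
32 | potassium salt of the α-carbanion of phosphonoacetate 30 | [K+].CC1=CC[C@H]2C(C)(C)C[C@H](O[Si](C)(C)C(C)(C)C)C[C@]2(C)[C@H]1CC[C@H](C)CCOC(=O)[CH-]P(=O)(OCC(F)(F)F)OCC(F)(F)F | intermediate
33 | (13S)-2α-[(tert-butyldimethylsilyl)oxy]labd-7-en-15-yl (Z)-3-{4-[(tert-butyldimethylsilyl)oxy]phenyl}prop-2-enoate | CC1=CC[C@H]2C(C)(C)C[C@H](O[Si](C)(C)C(C)(C)C)C[C@]2(C)[C@H]1CC[C@H](C)CCOC(=O)/C=C\c1ccc(O[Si](C)(C)C(C)(C)C)cc1 | intermediate
34 | (2S,5S,9S,10S,13S)-2-hydroxylabd-7-en-15-yl (Z)-3-(4-hydroxyphenyl)prop-2-enoate (labd-7-ene-2α,15-diol 15-(Z)-p-coumarate) | CC1=CC[C@H]2C(C)(C)C[C@H](O)C[C@]2(C)[C@H]1CC[C@H](C)CCOC(=O)/C=C\c1ccc(O)cc1 | target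

## Step count and least certain steps

Total step count: 24. Longest linear sequence: 20 steps (1 to 34 through steps 1–14 and 19–24); phosphonium salt 24 is made in 4 steps (15–18) from 20.

**Step 6 (key step, Proposed new method).** The cycloaddition may be outrun by thermal side paths: a 1,5-hydrogen shift from the C20 methyl into the diene, ynoate-to-allenoate isomerisation, or oligomerisation. The cause is that the transition state needs an s-cis ester and an axial C2–O bond syn to the 4α-methyl. The fallback uses the known intermolecular reaction and sets out from silyl diene 5. Heating 5 with methyl but-2-ynoate (toluene, 110–140 °C) should give methyl 2α-[(tert-butyldimethylsilyl)oxy]drima-5,8-dien-11-oate F1 in the ortho-type orientation. Facial control by C2 is lost, so the 10-epimer is expected alongside and must be separated. Allylic oxidation (Mn(OAc)3·2H2O, t-BuOOH) would give methyl 2α-[(tert-butyldimethylsilyl)oxy]-7-oxodrima-5,8-dien-11-oate F2, and hydrogenation (H2, Pd/C) returns to the route at 13.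

**Step 12.** The Mitsunobu displacement at the hindered secondary allylic C7 may be overtaken by elimination to a 6,8-diene, or stall at the oxyphosphonium stage. The fallback sets out from enone 13. Condensation with TsNHNH2 gives methyl 2α-[(tert-butyldimethylsilyl)oxy]-7-[2-(4-methylbenzenesulfonyl)hydrazinylidene]drim-8-en-11-oate F3. Reduction with catecholborane followed by NaOAc·3H2O (reductive transposition of an enone tosylhydrazone) moves the olefin to C7=C8. Hydride is expected on the α face of C7, so hydrogen reaches C9 from the β face and the product is methyl 2α-[(tert-butyldimethylsilyl)oxy]-9-epi-drim-7-en-11-oate F4. Deprotonation of F4 at C9 (LiN(i-Pr)2, THF, −78 °C; now the α-hydrogen, so only the endocyclic dienolate can form) and kinetic protonation from the α face returns to the route at 17.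

**Step 9.** Over-reduction of the doubly activated C8=C9 bond, or incomplete α-face selectivity at C5, may erode the material. The fallback changes the order so that the hydrogenation meets an isolated olefin and an unactivated enoate; it sets out from lactone 9. Methanolysis (K2CO3, MeOH, 0 °C) gives methyl 2α-hydroxydrima-5,8-dien-11-oate F5. Hydrogenation (H2, Pd/C), which is known to be selective for C5=C6 with α-face delivery in acetylenedicarboxylate adducts of this diene class, gives methyl 2α-hydroxydrim-8-en-11-oate F6. Silylation gives methyl 2α-[(tert-butyldimethylsilyl)oxy]drim-8-en-11-oate F7, and allylic oxidation of the ring methylene C7 (CrO3, 3,5-dimethylpyrazole, CH2Cl2, −20 °C) returns to the route at 13.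

**Step 19.** The basic ylide may enolise aldehyde 19, which would epimerise C9 or conjugate the olefin to C8=C9. The fallback avoids the aldehyde and the olefin altogether and sets out from alcohol 18. Tf2O and pyridine give 2α-[(tert-butyldimethylsilyl)oxy]drim-7-en-11-yl trifluoromethanesulfonate F8. Iodide 23 is converted with Mg in THF into {(2R)-4-[(tert-butyldimethylsilyl)oxy]-2-methylbutyl}magnesium iodide F9. Copper-catalysed coupling of F8 with F9 (Li2CuCl4, THF, −40 °C) forms C11–C12 directly and returns to the route at 27.

**Step 16.** The two primary hydroxyls may not be discriminated well enough, and the regioisomeric silyl ether would be hard to remove. The fallback sets out from diol 21. Oxidative lactonisation (TEMPO, PhI(OAc)2), which starts at the less hindered carbinol, gives (4R)-4-methyloxolan-2-one F10. Me3SiI opens the lactone at the O–CH2 carbon and aqueous work-up gives (3R)-4-iodo-3-methylbutanoic acid F11. BH3·SMe2 reduces the acid to (3R)-4-iodo-3-methylbutan-1-ol F12, and silylation (TBSCl, imidazole) returns to the route at 23.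

## Further compounds

F1 | step 6 | methyl 2α-[(tert-butyldimethylsilyl)oxy]drima-5,8-dien-11-oate | CC1=C(C(=O)OC)[C@@]2(C)C[C@@H](O[Si](C)(C)C(C)(C)C)CC(C)(C)C2=CC1
F2 | step 6 | methyl 2α-[(tert-butyldimethylsilyl)oxy]-7-oxodrima-5,8-dien-11-oate | CC1=C(C(=O)OC)[C@@]2(C)C[C@@H](O[Si](C)(C)C(C)(C)C)CC(C)(C)C2=CC1=O
F3 | step 12 | methyl 2α-[(tert-butyldimethylsilyl)oxy]-7-[2-(4-methylbenzenesulfonyl)hydrazinylidene]drim-8-en-11-oate | CC1=C(C(=O)OC)[C@@]2(C)C[C@@H](O[Si](C)(C)C(C)(C)C)CC(C)(C)[C@@H]2CC1=NNS(=O)(=O)c1ccc(C)cc1
F4 | step 12 | methyl 2α-[(tert-butyldimethylsilyl)oxy]-9-epi-drim-7-en-11-oate (9β-H) | CC1=CC[C@H]2C(C)(C)C[C@H](O[Si](C)(C)C(C)(C)C)C[C@]2(C)[C@@H]1C(=O)OC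
F5 | step 9 | methyl 2α-hydroxydrima-5,8-dien-11-oate | CC1=C(C(=O)OC)[C@@]2(C)C[C@@H](O)CC(C)(C)C2=CC1
F6 | step 9 | methyl 2α-hydroxydrim-8-en-11-oate (5α-H) | CC1=C(C(=O)OC)[C@@]2(C)C[C@@H](O)CC(C)(C)[C@@H]2CC1
F7 | step 9 | methyl 2α-[(tert-butyldimethylsilyl)oxy]drim-8-en-11-oate | CC1=C(C(=O)OC)[C@@]2(C)C[C@@H](O[Si](C)(C)C(C)(C)C)CC(C)(C)[C@@H]2CC1
F8 | step 19 | 2α-[(tert-butyldimethylsilyl)oxy]drim-7-en-11-yl trifluoromethanesulfonate | CC1=CC[C@H]2C(C)(C)C[C@H](O[Si](C)(C)C(C)(C)C)C[C@]2(C)[C@H]1COS(=O)(=O)C(F)(F)F
F9 | step 19 | {(2R)-4-[(tert-butyldimethylsilyl)oxy]-2-methylbutyl}magnesium iodide | I[Mg]C[C@H](C)CCO[Si](C)(C)C(C)(C)C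
F10 | step 16 | (4R)-4-methyloxolan-2-one | C[C@H]1COC(=O)C1
F11 | step 16 | (3R)-4-iodo-3-methylbutanoic acid | IC[C@H](C)CC(=O)O
F12 | step 16 | (3R)-4-iodo-3-methylbutan-1-ol | IC[C@H](C)CCO
A1 | alternative 1 | 2,6-dimethyl-1,4-benzoquinone | CC1=CC(=O)C=C(C)C1=O
A2 | alternative 1 | 4-methyl-2-(triisopropylsilyloxy)penta-1,3-diene | C=C(O[Si](C(C)C)(C(C)C)C(C)C)C=C(C)C
A3 | alternative 1 | cis-fused 2-(triisopropylsilyloxy)-4,4,8,10-tetramethyloctalin-2,7-diene-6,9-dione (labdane locants) | CC1=CC(=O)[C@@H]2C(C)(C)C=C(O[Si](C(C)C)(C(C)C)C(C)C)C[C@]2(C)C1=O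
A4 | alternative 2 | methyl 2α-[(tert-butyldimethylsilyl)oxy]-13,14,15,16-tetranorlabd-7-en-12-oate | CC1=CC[C@H]2C(C)(C)C[C@H](O[Si](C)(C)C(C)(C)C)C[C@]2(C)[C@H]1CC(=O)OC
A5 | alternative 3 | 2α-[(tert-butyldimethylsilyl)oxy]-4,4,8,10-tetramethyloctalin-5,7-dien-9-one (labdane locants) | CC1=CC=C2C(C)(C)C[C@H](O[Si](C)(C)C(C)(C)C)C[C@]2(C)C1=O
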